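1.16 was the number I took from the two earlier runs: the substrate lost per unit of reagent charged, my loss ratio, which is the rate at which substrate falls divided by the rate at which reagent falls, taken over a whole run so that time drops out.

| setting | autumn | winter | amber | grey | ochre |
|---|---|---|---|---|---|
| substrate | 0.20 M | 0.20 M | 0.20 M | 0.20 M | 0.20 M |
| reagent | 0.80 equiv | 0.80 equiv | 0.800 equiv | 0.800 equiv | 0.800 equiv |
| scavenger | 1.2 equiv | 3.1 equiv | 1.00 equiv | 1.50 equiv | 2.20 equiv |
| remark | run made earlier | run made earlier |  |  |  |
| time |  |  | 5.0 h | 5.0 h | 5.0 h |

| run | time / h | substrate / % | target / % |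
|---|---|---|---|
| autumn | 0.417 | 30 | 3 |
| autumn | 0.667 | 24 | 1 |
| autumn | 1.00 | 18 | 1 |
| autumn | 1.33 | 13 | 3 |
| autumn | 2.00 | 12 | 0 |
| autumn | 3.00 | 10 | 2 |
| autumn | 5.00 | 6 | 0 |
| winter | 0.250 | 42 | 2 |
| winter | 0.833 | 21 | 1 |
| winter | 1.33 | 13 | 3 |
| winter | 2.00 | 12 | 2 |
| winter | 3.00 | 8 | 0 |
| winter | 4.00 | 7 | 0 |
| winter | 5.00 | 9 | 0 |

(standard deviation of a reading: 1.5 percentage points)

1. part of the substrate that has reacted at the end, amber
2. part of the substrate that has reacted at the end, grey
3. part of the substrate that has reacted at the end, ochre
4. what raising the equivalents of scavenger from its lowest to its highest value here does to the part of the substrate that has reacted (changes below 5 percentage points count as none) (no change / it falls / it rises)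



I went through the flask slowly, using the readings. In the first instants the fall was steep, for winter's substrate already read 42% at 0.250 h. In the middle, autumn's substrate read 18% at 1.00 h, and so it reached the 20.0% that one reagent per substrate would leave, but it kept falling, to 6% at 5.00 h, so I supposed that substrate had a second way out which cost no reagent. The target never read above 3% in either run. At the end the fall was slow, with winter reading 9% at 5.00 h, and the mean of that and autumn's last reading gave my ratio. I read this tail as the reagent, the limiting reagent, nearing the end of its charge; on that reading, and with the substrate concentration and the time held as in those runs, I took the part reacted at the end as the loss ratio times the equivalents of reagent. I left scavenger out of the reckoning, for at 1.2 equiv in autumn and at 3.1 equiv in winter the substrate read the same 13% at 1.33 h. With 0.800 equiv of reagent in amber, grey and ochre I therefore reckoned 92.5% for each and no trend, though amber's 1.00 equiv lay below the tested span.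

The forecast, holding that the two curves “overlap within the scatter”, gave 93% for amber, 93% for grey, 93% for ochre and, for the trend, no change.

The flasks gave 92.1%, 92.1% and 92.1%, and the trend was no change, a change of 0.038 percentage points.

    substrate + reagent → intermediate + released group (k = 0.570 L mol⁻¹ min⁻¹)
    intermediate ⇌ target (K = 0.330, k = 0.360 min⁻¹)
    intermediate ⇌ isomer of the product (K = 4.70, k = 0.0470 min⁻¹)
    substrate + released group ⇌ idle adduct, settled at all times (K = 3.00 L mol⁻¹)
    scavenger + released group → scavenged by-product (k = 7.60 L mol⁻¹ min⁻¹)
    substrate + target → side product (k = 0.880 L mol⁻¹ min⁻¹)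
    target → over-reaction product (k = 0.240 min⁻¹)

In grey at 5.00 h, with 0.59% of the reagent's charge left, the first step used substrate 1.8 times as fast as its loss with target to side product, which makes 1.56 substrates lost per reagent at that moment, above the 1.15 per reagent charged over the whole of grey. Carried to the neighbour of grey with 0.320 equiv of reagent, my loss ratio gives 37.0% reacted, and that flask stood at 42.0%.

The earlier runs and the new flask were generated by integration on assumed constants; scatter was added.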